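(The runs are simulated with constants of no real substance.)

The starting material left in the red run at its last reading, 75.6% of the charge, is more than the 70.0% the question looks at, so the answer lies beyond the readings.

| flask | starting material | free catalyst | remark |
|---|---|---|---|
| ochre | 11 mM | 0.11 mM | run made earlier |
| grey | 16 mM | 0.11 mM | run made earlier |
| red | 22 mM | 0.17 mM | run made earlier |
| flask | 22 mM | 0.11 mM |  |

| run | time / min | target / % | starting material / % |
|---|---|---|---|
| ochre | 3.00 | 11.0 | 89.6 |
| ochre | 6.00 | 15.1 | 85.4 |
| ochre | 10.0 | 17.1 | 82.6 |
| ochre | 12.0 | 19.1 | 81.7 |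
| ochre | 15.0 | 19.2 | 80.0 |
| grey | 1.33 | 6.0 | 94.6 |
| grey | 2.50 | 8.8 | 91.6 |
| grey | 4.00 | 12.0 | 88.0 |
| grey | 8.00 | 17.1 | 84.1 |
| grey | 15.0 | 21.4 | 79.2 |
| red | 3.00 | 12.1 | 87.2 |
| red | 6.00 | 18.8 | 82.5 |
| red | 10.0 | 22.0 | 78.0 |
| red | 12.0 | 24.0 | 76.7 |
| red | 15.0 | 25.7 | 75.6 |

(readings scatter by 0.5 percentage points)



- apparent order in free catalyst when 30% of the starting material are converted (percent change of the rate of making target for one percent more free catalyst charged)

The flask must make 60.0 turnovers per catalyst charged: this turnover demand, the fraction converted times the charge of starting material over the charge of catalyst, is a turnover number. The red run shows 33.3 at its last reading, fewer. My own bracket assumes that the percent curves are stretched copies and neglects the different charges of starting material in red and grey; on that assumption the order is the log of the time ratio at equal conversion over the log of the catalyst ratio. Its bounds are read near a target of 18.8%, short of the 30% conversion asked about, and are carried there by the same assumption.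

Red at 6.00 min stands above grey at 8.00 min, which gives the lower bound:

order ≥ 0.661

The same red reading stands below grey at 15.0 min, which gives the upper bound:

order ≤ 2.10

Interpolating on red replaces these by two point readings, each carrying the scatter:

0.973 and 1.11

The forecast, 1, lies between them: “roughly first order in catalyst at fixed conversion”.

The flask gives 0.87, inside the wide bracket and below the forecast.

    catalyst intermediate → free catalyst + target (k = 0.280 /s)
    2 free catalyst → spent catalyst (k = 170 /M/s)
    starting material + free catalyst → catalyst intermediate (k = 19.0 /M/s)
    free catalyst ⇌ dormant form (K = 4.10, k = 8.60 × 10⁻⁴ /s)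

At 25.0 min the flask holds 83.4% of its catalyst as spent catalyst. It meets its demand of 60.0 turnovers in 45.4 min, a mean of 1.32 /min. With twice the free catalyst the demand falls to 30.0 turnovers and the time to 20.6 min, a mean of 1.46 /min, higher.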